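**Assumption:** the SMILES is read as (6S,7R,8R,10R) with a cis-fused 6,12-lactone and a 4Z olefin; germacrane numbering is used (C1 furanone C=O, C2, C3 furanone C–O, C4=C5, C6 lactone O–CH, C7, C8 ester carbon, C9, C10 quaternary carbon, C11–C13 methylene lactone, C14 methyl, C15 CH2OH).

## Retrosynthetic overview

1. Target 35 ⇐ C15 desilylation and C8 tiglation of furanone alcohol 32; the furanone ring (formed last) ⇐ 5-endo O-cyclisation of the C10-hydroxy ynone.
2. Ten-membered carbocycle (second ring) ⇐ intramolecular CrCl2-mediated alkynyl–aldehyde closure of C1–C2 in iodoalkyne aldehyde 27.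
3. C6–C7 bond and the cis α-methylene-γ-butyrolactone (first ring) ⇐ intermolecular zinc Barbier allylation/lactonisation of enynal 7 with allylic bromide 21; C6 and C7 are set from C8.
4. 21 ⇐ Morita–Baylis–Hillman reaction and SN2′ bromination of aldehyde 18 ⇐ (R)-solketal (C8), Wittig, Sharpless epoxidation (C10), LiAlH4 opening; 7 ⇐ but-2-yne-1,4-diol by hydroalumination/iodination and Sonogashira coupling.
5. Ring order: lactone → ten-membered ring → furanone.

## Route

### West fragment (steps 1–4)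

Step 1
Reactants: 1 but-2-yne-1,4-diol
Product: 2 4-[(tert-butyldiphenylsilyl)oxy]but-2-yn-1-ol
Conditions: 1 (3 equiv), imidazole, TBDPSCl (1 equiv), DMF, 0 °C → rt
Reagents that add atoms: tert-butyl(chloro)diphenylsilane, CC(C)(C)[Si](Cl)(c1ccccc1)c1ccccc1
Why: Statistical monosilylation (silyl ether formation) of a symmetrical diol used in excess gives the mono-ether cleanly; no stereocentre is involved.

Step 2
Reactants: 2 4-[(tert-butyldiphenylsilyl)oxy]but-2-yn-1-ol
Product: 4 (2Z)-4-[(tert-butyldiphenylsilyl)oxy]-3-iodobut-2-en-1-ol, via cyclic vinylalanate 3 (not isolated)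
Conditions: NaAlH2(OCH2CH2OMe)2 (1.6 equiv), THF, 0 °C → rt; EtOAc; then I2, THF, −78 → 0 °C
Reagents that add atoms: iodine, II
Why: Alkoxide-directed trans-hydroalumination of the propargylic alcohol puts aluminium on C3 in a five-membered alanate, and iodinolysis with retention gives the Z-iodoalkene (I cis to CH2OH) that fixes the C4=C5 geometry.

Step 3
Reactants: 4 (2Z)-4-[(tert-butyldiphenylsilyl)oxy]-3-iodobut-2-en-1-ol; 5 ethynyl(trimethyl)silane
Product: 6 (2E)-3-{[(tert-butyldiphenylsilyl)oxy]methyl}-5-(trimethylsilyl)pent-2-en-4-yn-1-ol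
Conditions: Pd(PPh3)2Cl2 (3 mol %), CuI (6 mol %), Et3N, THF, rt
Reagents that add atoms: none
Why: Sonogashira coupling proceeds with retention of olefin geometry, so the alkyne (future C3–C2) ends cis to the CH2OH carbon (future C6).

Step 4
Reactants: 6 (2E)-3-{[(tert-butyldiphenylsilyl)oxy]methyl}-5-(trimethylsilyl)pent-2-en-4-yn-1-ol
Product: 7 (2E)-3-{[(tert-butyldiphenylsilyl)oxy]methyl}-5-(trimethylsilyl)pent-2-en-4-ynal
Conditions: Dess–Martin periodinane, NaHCO3, CH2Cl2, 0 °C → rt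
Reagents that add atoms: none
Why: Buffered Dess–Martin oxidation of the allylic alcohol gives the enal without olefin isomerisation, and CHO cis to the slim alkynyl group is also the thermodynamic isomer.

### East fragment (steps 5–14)

Step 5
Reactants: 8 [(4R)-2,2-dimethyl-1,3-dioxolan-4-yl]methanol ((R)-solketal); 9 ethyl 2-(triphenylphosphoranylidene)propanoate
Product: 11 ethyl (2E)-3-[(4R)-2,2-dimethyl-1,3-dioxolan-4-yl]-2-methylprop-2-enoate, via (4S)-glyceraldehyde acetonide 10 (not isolated)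
Conditions: TEMPO (10 mol %), PhI(OAc)2 (1.1 equiv), CH2Cl2, rt; then 9 (1.3 equiv), rt
Reagents that add atoms: none
Why: TEMPO/PhI(OAc)2 oxidation gives the labile aldehyde, which is trapped in the same flask by an E-selective Wittig olefination with the stabilised ylide; C8 comes unchanged from the chiral pool.

Step 6
Reactants: 11 ethyl (2E)-3-[(4R)-2,2-dimethyl-1,3-dioxolan-4-yl]-2-methylprop-2-enoate
Product: 12 (2E)-3-[(4R)-2,2-dimethyl-1,3-dioxolan-4-yl]-2-methylprop-2-en-1-ol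
Conditions: i-Bu2AlH (2.5 equiv), CH2Cl2, −78 °C; Rochelle salt work-up
Reagents that add atoms: none
Why: 1,2-Reduction of the enoate with i-Bu2AlH gives the allylic alcohol without touching the acetonide or the olefin geometry.

Step 7
Reactants: 12 (2E)-3-[(4R)-2,2-dimethyl-1,3-dioxolan-4-yl]-2-methylprop-2-en-1-ol
Product: 13 [(2S,3S)-3-[(4S)-2,2-dimethyl-1,3-dioxolan-4-yl]-2-methyloxiran-2-yl]methanol
Conditions: Ti(OiPr)4 (10 mol %), L-(+)-diethyl tartrate (12 mol %), t-BuOOH (2 equiv), 4 Å MS, CH2Cl2, −20 °C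
Reagents that add atoms: tert-butyl hydroperoxide, CC(C)(C)OO
Why: Sharpless asymmetric epoxidation with L-(+)-tartrate gives the (2S,3S)-epoxide under reagent control (matched with the dioxolane centre), which sets the C10 C–O bond in the configuration of the target.

Step 8
Reactants: 13 [(2S,3S)-3-[(4S)-2,2-dimethyl-1,3-dioxolan-4-yl]-2-methyloxiran-2-yl]methanol
Product: 14 (2R)-3-[(4R)-2,2-dimethyl-1,3-dioxolan-4-yl]-2-methylpropane-1,2-diol
Conditions: LiAlH4 (2 equiv), THF, 0 °C → rt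
Reagents that add atoms: none
Why: Hydride opens the trisubstituted epoxide by SN2 attack at the secondary carbon C9 because the fully substituted C10 is blocked, leaving the tertiary C10 alcohol with its configuration untouched.

Step 9
Reactants: 14 (2R)-3-[(4R)-2,2-dimethyl-1,3-dioxolan-4-yl]-2-methylpropane-1,2-diol
Product: 15 (2R)-1-[(4R)-2,2-dimethyl-1,3-dioxolan-4-yl]-3-[(4-methoxyphenyl)methoxy]-2-methylpropan-2-ol
Conditions: NaH (1.1 equiv), PMBCl (1.05 equiv), Bu4NI (cat.), THF/DMF, 0 °C → rt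
Reagents that add atoms: 4-methoxybenzyl chloride, COc1ccc(CCl)cc1
Why: Williamson etherification is selective for the primary alkoxide over the hindered tertiary one, so only the C1 oxygen is protected.

Step 10
Reactants: 15 (2R)-1-[(4R)-2,2-dimethyl-1,3-dioxolan-4-yl]-3-[(4-methoxyphenyl)methoxy]-2-methylpropan-2-ol
Product: 16 (2R,4R)-5-[(4-methoxyphenyl)methoxy]-4-methylpentane-1,2,4-triol
Conditions: AcOH/H2O (4:1), 40 °C
Reagents that add atoms: none
Why: Mild acid hydrolysis cleaves the terminal acetonide while the PMB ether and both stereocentres are unaffected.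

Step 11
Reactants: 16 (2R,4R)-5-[(4-methoxyphenyl)methoxy]-4-methylpentane-1,2,4-triol
Product: 17 1-methoxy-4-({[(2R,4R)-2-methyl-2,4,5-tris(triethylsilyloxy)pentyl]oxy}methyl)benzene
Conditions: TESOTf (4 equiv), 2,6-lutidine (6 equiv), CH2Cl2, −78 → 0 °C
Reagents that add atoms: triethylsilyl trifluoromethanesulfonate, CC[Si](CC)(CC)OS(=O)(=O)C(F)(F)F
Why: The silyl triflate silylates primary, secondary and tertiary hydroxyls exhaustively without touching any stereocentre.

Step 12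
Reactants: 17 1-methoxy-4-({[(2R,4R)-2-methyl-2,4,5-tris(triethylsilyloxy)pentyl]oxy}methyl)benzene
Product: 18 (2R,4R)-5-[(4-methoxyphenyl)methoxy]-4-methyl-2,4-bis(triethylsilyloxy)pentanal
Conditions: (COCl)2 (4 equiv), DMSO (8 equiv), CH2Cl2, −78 → −40 °C; then Et3N, −78 → 0 °C
Reagents that add atoms: none
Why: Under Swern conditions only the unhindered primary TES ether is cleaved and oxidised to the aldehyde, and the low temperature keeps the α-silyloxy centre C8 intact.

Step 13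
Reactants: 18 (2R,4R)-5-[(4-methoxyphenyl)methoxy]-4-methyl-2,4-bis(triethylsilyloxy)pentanal; 19 methyl prop-2-enoate
Product: 20 methyl (4R,6R)-3-hydroxy-7-[(4-methoxyphenyl)methoxy]-6-methyl-2-methylidene-4,6-bis(triethylsilyloxy)heptanoate (both C3 epimers)
Conditions: 19 (10 equiv, neat), DABCO (1 equiv), MeOH (2 equiv), rt, 3–5 d
Reagents that add atoms: none
Why: The Morita–Baylis–Hillman reaction attaches C11–C13 to the activated α-alkoxy aldehyde; the new carbinol centre is formed as a mixture, which does not matter because it is erased in step 14.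

Step 14
Reactants: 20 methyl (4R,6R)-3-hydroxy-7-[(4-methoxyphenyl)methoxy]-6-methyl-2-methylidene-4,6-bis(triethylsilyloxy)heptanoate
Product: 21 methyl (2Z,4R,6R)-2-(bromomethyl)-7-[(4-methoxyphenyl)methoxy]-6-methyl-4,6-bis(triethylsilyloxy)hept-2-enoate
Conditions: NBS (1.5 equiv) premixed with Me2S (1.8 equiv), CH2Cl2, 0 °C → rt
Reagents that add atoms: N-bromosuccinimide, O=C1CCC(=O)N1Br
Why: Corey–Kim-type activation of the allylic alcohol followed by SN2′ return of bromide gives the thermodynamically preferred Z-2-(bromomethyl)enoate (C8 cis to CH2Br) under neutral conditions that spare the silyl ethers.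

### Fragment union and endgame (steps 15–23)

Step 15
Reactants: 21 methyl (2Z,4R,6R)-2-(bromomethyl)-7-[(4-methoxyphenyl)methoxy]-6-methyl-4,6-bis(triethylsilyloxy)hept-2-enoate; 7 (2E)-3-{[(tert-butyldiphenylsilyl)oxy]methyl}-5-(trimethylsilyl)pent-2-en-4-ynal
Product: 24 cis-lactone (6S,7S,8R,10R) carrying the TMS-enyne, C15-OTBDPS, C8/C10-OTES and C1-OPMB groups, via allylzinc bromide 22 (not isolated), via syn hydroxy ester 23 (not isolated)
Conditions: Zn dust (5 equiv), THF/sat. aq NH4Cl (3:1), 0 °C → rt; then PPTS (0.2 equiv), toluene, 50 °C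
Reagents that add atoms: none
Why: This Barbier-type carbonyl allylation joins the two fragments at C6–C7 through a closed chair transition state in which the Z-allylzinc holds C8 axial and the aldehyde substituent equatorial, giving the syn adduct that lactonises to the cis-lactone (C6), while C7 is set by 1,2-induction from C8 (H8 eclipsing the olefin, aldehyde approaching anti to the C9 branch); minor isomers are removed by chromatography.

Step 16
Reactants: 24 cis-lactone (6S,7S,8R,10R) with C1-OPMB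
Product: 25 C1 primary alcohol of the cis-lactone (6S,7S,8R,10R)
Conditions: DDQ (1.5 equiv), CH2Cl2/pH 7 phosphate buffer (10:1), 0 °C → rt
Reagents that add atoms: none
Why: Oxidative cleavage of the PMB ether by DDQ under buffered conditions frees only the C1 hydroxyl and leaves the silyl ethers, the enyne and the methylene lactone intact.

Step 17
Reactants: 25 C1 primary alcohol of the cis-lactone
Product: 26 iodoalkyne alcohol (6S,7S,8R,10R)
Conditions: N-iodosuccinimide (1.3 equiv), AgNO3 (10 mol %), acetone, rt, dark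
Reagents that add atoms: N-iodosuccinimide, O=C1CCC(=O)N1I
Why: Silver-catalysed iododesilylation converts the alkynylsilane directly into the 1-iodoalkyne needed for the chromium-mediated closure.

Step 18
Reactants: 26 iodoalkyne alcohol
Product: 27 iodoalkyne aldehyde (6S,7S,8R,10R)
Conditions: Dess–Martin periodinane, NaHCO3, CH2Cl2, 0 °C → rt
Reagents that add atoms: none
Why: Dess–Martin oxidation gives the C1 aldehyde, which cannot epimerise because C10 is fully substituted.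

Step 19
Reactants: 27 iodoalkyne aldehyde
Product: 29 ten-membered propargylic alcohol (6S,7S,8R,10R; both C1 epimers), via alkynylchromium dichloride 28 (not isolated)
Conditions: CrCl2 (8 equiv), NiCl2 (2 mol %), degassed THF, rt, syringe-pump addition of 27 over 8 h (final 2 mM)
Reagents that add atoms: none
Why: The intramolecular Nozaki–Hiyama–Kishi-type alkynylation is chemoselective for the aldehyde, and the cis-lactone holds both chains on one face, which favours closure of the C1–C2 bond at high dilution; the C1 carbinol mixture is oxidised away in step 20.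

Step 20
Reactants: 29 ten-membered propargylic alcohol
Product: 30 ten-membered ynone (6S,7S,8R,10R)
Conditions: Dess–Martin periodinane, NaHCO3, CH2Cl2, 0 °C
Reagents that add atoms: none
Why: Dess–Martin oxidation of the propargylic alcohol gives the conjugated ynone and removes the stereocentre at C1.

Step 21
Reactants: 30 ten-membered ynone
Product: 32 furanone alcohol (3aR,4R,6R,10Z,11aS) with C8-OH and C15-OTBDPS, via dihydroxy ynone 31 (not isolated)
Conditions: HF·pyridine, pyridine, THF, 0 °C → rt; aqueous work-up, then Ph3PAuNTf2 (5 mol %), CH2Cl2, rt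
Reagents that add atoms: none
Why: Buffered HF removes both TES ethers but not the primary TBDPS ether, and the freed C10 hydroxyl adds 5-endo-dig to the gold-activated ynone (intramolecular oxa-Michael) to give the 3(2H)-furanone; the C10–O bond is never broken, so its configuration is kept.

Step 22
Reactants: 32 furanone alcohol; 33 (2E)-2-methylbut-2-enoic acid (tiglic acid)
Product: 34 C8 tiglate, C15-OTBDPS (3aR,4R,6R,10Z,11aS)
Conditions: 33 (3 equiv), 2,4,6-trichlorobenzoyl chloride (3 equiv), Et3N, THF, rt; then 32, DMAP, toluene, rt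
Reagents that add atoms: none
Why: Yamaguchi esterification acylates the hindered secondary C8 hydroxyl with retention at C8 and without changing the E geometry of the tiglate.

Step 23
Reactants: 34 C8 tiglate, C15-OTBDPS
Product: 35 target, [(3aR,4R,6R,10Z,11aS)-10-(hydroxymethyl)-6-methyl-3-methylidene-2,7-dioxo-2,3,3a,4,5,6,7,11a-octahydro-6,9-epoxycyclodeca[b]furan-4-yl] (2E)-2-methylbut-2-enoate
Conditions: HF·pyridine, THF, 0 °C → rt
Reagents that add atoms: none
Why: Fluoride-mediated desilylation under non-basic conditions frees the allylic C15 hydroxyl without affecting the tiglate, the methylene lactone or the furanone.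

## Compound list

1 | but-2-yne-1,4-diol | OCC#CCO | starting material
2 | 4-[(tert-butyldiphenylsilyl)oxy]but-2-yn-1-ol | OCC#CCO[Si](c1ccccc1)(c1ccccc1)C(C)(C)C | intermediate
3 | cyclic vinylalanate: sodium 2,2-bis(2-methoxyethoxy)-2,5-dihydro-1,2-oxaluminol-2-uide bearing the CH2OTBDPS group on the Al-bound carbon | [Na+].COCCO[Al-]1(OCCOC)OCC=C1CO[Si](c1ccccc1)(c1ccccc1)C(C)(C)C | intermediate
4 | (2Z)-4-[(tert-butyldiphenylsilyl)oxy]-3-iodobut-2-en-1-ol | OC/C=C(\I)CO[Si](c1ccccc1)(c1ccccc1)C(C)(C)C | intermediate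
5 | ethynyl(trimethyl)silane | C#C[Si](C)(C)C | starting material
6 | (2E)-3-{[(tert-butyldiphenylsilyl)oxy]methyl}-5-(trimethylsilyl)pent-2-en-4-yn-1-ol (alkyne cis to CH2OH) | OC/C=C(\C#C[Si](C)(C)C)CO[Si](c1ccccc1)(c1ccccc1)C(C)(C)C | intermediate
7 | (2E)-3-{[(tert-butyldiphenylsilyl)oxy]methyl}-5-(trimethylsilyl)pent-2-en-4-ynal (alkyne cis to CHO) | O=C/C=C(\C#C[Si](C)(C)C)CO[Si](c1ccccc1)(c1ccccc1)C(C)(C)C | intermediate
8 | [(4R)-2,2-dimethyl-1,3-dioxolan-4-yl]methanol ((R)-solketal) | OC[C@@H]1COC(C)(C)O1 | starting material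
9 | ethyl 2-(triphenylphosphoranylidene)propanoate | CCOC(=O)C(C)=P(c1ccccc1)(c1ccccc1)c1ccccc1 | starting material
10 | (4S)-2,2-dimethyl-1,3-dioxolane-4-carbaldehyde ((4S)-glyceraldehyde acetonide) | O=C[C@@H]1COC(C)(C)O1 | intermediate
11 | ethyl (2E)-3-[(4R)-2,2-dimethyl-1,3-dioxolan-4-yl]-2-methylprop-2-enoate | CCOC(=O)/C(C)=C/[C@@H]1COC(C)(C)O1 | intermediate
12 | (2E)-3-[(4R)-2,2-dimethyl-1,3-dioxolan-4-yl]-2-methylprop-2-en-1-ol | OC/C(C)=C/[C@@H]1COC(C)(C)O1 | intermediate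
13 | [(2S,3S)-3-[(4S)-2,2-dimethyl-1,3-dioxolan-4-yl]-2-methyloxiran-2-yl]methanol | OC[C@@]1(C)[C@H]([C@@H]2COC(C)(C)O2)O1 | intermediate
14 | (2R)-3-[(4R)-2,2-dimethyl-1,3-dioxolan-4-yl]-2-methylpropane-1,2-diol | OC[C@](C)(O)C[C@@H]1COC(C)(C)O1 | intermediate
15 | (2R)-1-[(4R)-2,2-dimethyl-1,3-dioxolan-4-yl]-3-[(4-methoxyphenyl)methoxy]-2-methylpropan-2-ol | COc1ccc(COC[C@](C)(O)C[C@@H]2COC(C)(C)O2)cc1 | intermediate
16 | (2R,4R)-5-[(4-methoxyphenyl)methoxy]-4-methylpentane-1,2,4-triol | COc1ccc(COC[C@](C)(O)C[C@@H](O)CO)cc1 | intermediate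
17 | 1-methoxy-4-({[(2R,4R)-2-methyl-2,4,5-tris(triethylsilyloxy)pentyl]oxy}methyl)benzene | COc1ccc(COC[C@](C)(O[Si](CC)(CC)CC)C[C@@H](O[Si](CC)(CC)CC)CO[Si](CC)(CC)CC)cc1 | intermediate
18 | (2R,4R)-5-[(4-methoxyphenyl)methoxy]-4-methyl-2,4-bis(triethylsilyloxy)pentanal | COc1ccc(COC[C@](C)(O[Si](CC)(CC)CC)C[C@@H](O[Si](CC)(CC)CC)C=O)cc1 | intermediate
19 | methyl prop-2-enoate (methyl acrylate) | C=CC(=O)OC | starting material
20 | methyl (4R,6R)-3-hydroxy-7-[(4-methoxyphenyl)methoxy]-6-methyl-2-methylidene-4,6-bis(triethylsilyloxy)heptanoate (both C3 epimers) | COc1ccc(COC[C@](C)(O[Si](CC)(CC)CC)C[C@@H](O[Si](CC)(CC)CC)C(O)C(=C)C(=O)OC)cc1 | intermediate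
21 | methyl (2Z,4R,6R)-2-(bromomethyl)-7-[(4-methoxyphenyl)methoxy]-6-methyl-4,6-bis(triethylsilyloxy)hept-2-enoate | COc1ccc(COC[C@](C)(O[Si](CC)(CC)CC)C[C@@H](O[Si](CC)(CC)CC)/C=C(\CBr)C(=O)OC)cc1 | intermediate
22 | allylzinc bromide: bromo{(2Z,4R,6R)-2-(methoxycarbonyl)-7-[(4-methoxyphenyl)methoxy]-6-methyl-4,6-bis(triethylsilyloxy)hept-2-en-1-yl}zinc | COc1ccc(COC[C@](C)(O[Si](CC)(CC)CC)C[C@@H](O[Si](CC)(CC)CC)/C=C(\C[Zn]Br)C(=O)OC)cc1 | intermediate
23 | syn hydroxy ester (6S,7S,8R,10R): methyl (3S,4S,5E)-6-{[(tert-butyldiphenylsilyl)oxy]methyl}-4-hydroxy-3-[(1R,3R)-4-[(4-methoxyphenyl)methoxy]-3-methyl-1,3-bis(triethylsilyloxy)butyl]-2-methylidene-8-(trimethylsilyl)oct-5-en-7-ynoate | COC(=O)C(=C)[C@@H]([C@@H](O)/C=C(/CO[Si](c1ccccc1)(c1ccccc1)C(C)(C)C)C#C[Si](C)(C)C)[C@H](O[Si](CC)(CC)CC)C[C@@](C)(O[Si](CC)(CC)CC)COCc1ccc(OC)cc1 | intermediate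
24 | cis-lactone (6S,7S,8R,10R): (4S,5S)-5-[(1E)-2-{[(tert-butyldiphenylsilyl)oxy]methyl}-4-(trimethylsilyl)but-1-en-3-yn-1-yl]-4-[(1R,3R)-4-[(4-methoxyphenyl)methoxy]-3-methyl-1,3-bis(triethylsilyloxy)butyl]-3-methylideneoxolan-2-one | C=C1C(=O)O[C@@H](/C=C(/CO[Si](c2ccccc2)(c2ccccc2)C(C)(C)C)C#C[Si](C)(C)C)[C@H]1[C@H](O[Si](CC)(CC)CC)C[C@@](C)(O[Si](CC)(CC)CC)COCc1ccc(OC)cc1 | intermediate
25 | C1 primary alcohol of the cis-lactone (6S,7S,8R,10R): as 24 with CH2OH in place of CH2OPMB | C=C1C(=O)O[C@@H](/C=C(/CO[Si](c2ccccc2)(c2ccccc2)C(C)(C)C)C#C[Si](C)(C)C)[C@H]1[C@H](O[Si](CC)(CC)CC)C[C@@](C)(O[Si](CC)(CC)CC)CO | intermediate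
26 | iodoalkyne alcohol (6S,7S,8R,10R): as 25 with C≡C–I in place of C≡C–SiMe3 | C=C1C(=O)O[C@@H](/C=C(/CO[Si](c2ccccc2)(c2ccccc2)C(C)(C)C)C#CI)[C@H]1[C@H](O[Si](CC)(CC)CC)C[C@@](C)(O[Si](CC)(CC)CC)CO | intermediate
27 | iodoalkyne aldehyde (6S,7S,8R,10R): (2R,4R)-4-[(2S,3S)-2-[(1E)-2-{[(tert-butyldiphenylsilyl)oxy]methyl}-4-iodobut-1-en-3-yn-1-yl]-4-methylidene-5-oxooxolan-3-yl]-2-methyl-2,4-bis(triethylsilyloxy)butanal | C=C1C(=O)O[C@@H](/C=C(/CO[Si](c2ccccc2)(c2ccccc2)C(C)(C)C)C#CI)[C@H]1[C@H](O[Si](CC)(CC)CC)C[C@@](C)(O[Si](CC)(CC)CC)C=O | intermediate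
28 | alkynylchromium dichloride: as 27 with C≡C–CrCl2 in place of C≡C–I | C=C1C(=O)O[C@@H](/C=C(/CO[Si](c2ccccc2)(c2ccccc2)C(C)(C)C)C#C[Cr](Cl)Cl)[C@H]1[C@H](O[Si](CC)(CC)CC)C[C@@](C)(O[Si](CC)(CC)CC)C=O | intermediate
29 | ten-membered propargylic alcohol (6S,7S,8R,10R; both C1 epimers): 15-(tert-butyldiphenylsilyloxy)-1-hydroxy-8,10-bis(triethylsilyloxy)germacra-4,11(13)-dien-2-yn-12,6-olide, cis-fused lactone, C3 and C6 cis on C4=C5 | C=C1C(=O)O[C@H]2/C=C(/CO[Si](c3ccccc3)(c3ccccc3)C(C)(C)C)C#CC(O)[C@@](C)(C[C@@H](O[Si](CC)(CC)CC)[C@@H]12)O[Si](CC)(CC)CC | intermediate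
30 | ten-membered ynone (6S,7S,8R,10R): 1-oxo analogue of 29 | C=C1C(=O)O[C@H]2/C=C(/CO[Si](c3ccccc3)(c3ccccc3)C(C)(C)C)C#CC(=O)[C@@](C)(C[C@@H](O[Si](CC)(CC)CC)[C@@H]12)O[Si](CC)(CC)CC | intermediate
31 | dihydroxy ynone (6S,7R,8R,10R): 8,10-dihydroxy analogue of 30 | C=C1C(=O)O[C@H]2/C=C(/CO[Si](c3ccccc3)(c3ccccc3)C(C)(C)C)C#CC(=O)[C@@](C)(C[C@@H](O)[C@@H]12)O | intermediate
32 | furanone alcohol: (3aR,4R,6R,10Z,11aS)-10-{[(tert-butyldiphenylsilyl)oxy]methyl}-4-hydroxy-6-methyl-3-methylidene-3a,4,5,6-tetrahydro-6,9-epoxycyclodeca[b]furan-2,7(3H,11aH)-dione | C=C1C(=O)O[C@H]2/C=C(/CO[Si](c4ccccc4)(c4ccccc4)C(C)(C)C)C3=CC(=O)[C@@](C)(C[C@@H](O)[C@@H]12)O3 | intermediate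
33 | (2E)-2-methylbut-2-enoic acid (tiglic acid) | C/C=C(\C)C(=O)O | starting material
34 | C8 tiglate, C15-OTBDPS: [(3aR,4R,6R,10Z,11aS)-10-{[(tert-butyldiphenylsilyl)oxy]methyl}-6-methyl-3-methylidene-2,7-dioxo-2,3,3a,4,5,6,7,11a-octahydro-6,9-epoxycyclodeca[b]furan-4-yl] (2E)-2-methylbut-2-enoate | C=C1C(=O)O[C@H]2/C=C(/CO[Si](c4ccccc4)(c4ccccc4)C(C)(C)C)C3=CC(=O)[C@@](C)(C[C@@H](OC(=O)/C(C)=C/C)[C@@H]12)O3 | intermediate
35 | [(3aR,4R,6R,10Z,11aS)-10-(hydroxymethyl)-6-methyl-3-methylidene-2,7-dioxo-2,3,3a,4,5,6,7,11a-octahydro-6,9-epoxycyclodeca[b]furan-4-yl] (2E)-2-methylbut-2-enoate | C=C1C(=O)O[C@H]2/C=C(/CO)C3=CC(=O)[C@@](C)(C[C@@H](OC(=O)/C(C)=C/C)[C@@H]12)O3 | target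

## Step count and risks

Total steps: 23. Longest linear sequence: 19 steps (8 → 35: steps 5–14, then 15–23). The west branch contributes steps 1–4.

The three steps most likely to fail:

**Step 13** (Morita–Baylis–Hillman reaction on a hindered α-silyloxy aldehyde: slow conversion or erosion of C8). The fallback sets out from 18 and makes the same bond by stoichiometric vinylalumination instead of amine catalysis. Methyl propiolate is hydroaluminated with i-Bu2AlH and N-methylmorpholine N-oxide in THF at 0 °C to give [1-(methoxycarbonyl)ethenyl]bis(2-methylpropyl)alumane F1. F1 adds to 18 at 0 °C → rt under non-basic conditions, and the route is rejoined at 20.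

**Step 15** (facial selectivity relative to C8 and the syn/anti ratio in the zinc Barbier union). The fallback sets out from 20 (with 7) and replaces the transient allylzinc by an isolable, geometrically defined allylboron reagent under catalyst control. Ac2O, DMAP and pyridine give allylic acetate F2. SN2′ borylation (B2pin2, Pd2(dba)3, toluene, 50 °C) gives allylboronate F3, with C8 cis to the CH2B group. Allylboration of 7 catalysed by the chiral BINOL-derived phosphoric acid (R)-TRIP (toluene, −30 °C → rt) goes through a closed chair transition state that is syn-specific, with the aldehyde face set by the catalyst (the antipode of the acid is tried if mismatched), and gives borate F4. Hydrolytic work-up gives 23, PPTS closes the lactone, and the route is rejoined at 24.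

**Step 19** (ten-membered ring closure by CrCl2-mediated alkynylation: oligomerisation or no closure). The fallback moves the ring-closing bond from C1–C2 to C3–C4 and keeps the same fragment union. It sets out from 4 (with 21). Dess–Martin oxidation of 4 gives iodo enal F5. Zinc Barbier union of F5 with 21 under the step 15 conditions gives hydroxy ester F6 and, after PPTS, iodovinyl cis-lactone F7. DDQ then gives primary alcohol F8, and Dess–Martin oxidation gives aldehyde F9. HC≡CMgBr (THF, −78 °C) gives terminal propargylic alcohol F10 as both C1 epimers. An intramolecular Sonogashira coupling (Pd(PPh3)4, CuI, Et3N, THF, high dilution) forms the C3–C4 bond, and the route is rejoined at 29.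

## Further compounds

F1 | step 13 | [1-(methoxycarbonyl)ethenyl]bis(2-methylpropyl)alumane | C=C(C(=O)OC)[Al](CC(C)C)CC(C)C
F2 | step 15 | allylic acetate: methyl (4R,6R)-3-acetoxy-7-[(4-methoxyphenyl)methoxy]-6-methyl-2-methylidene-4,6-bis(triethylsilyloxy)heptanoate (both C3 epimers) | COc1ccc(COC[C@](C)(O[Si](CC)(CC)CC)C[C@@H](O[Si](CC)(CC)CC)C(OC(C)=O)C(=C)C(=O)OC)cc1
F3 | step 15 | allylboronate: methyl (2E,4R,6R)-7-[(4-methoxyphenyl)methoxy]-6-methyl-2-[(4,4,5,5-tetramethyl-1,3,2-dioxaborolan-2-yl)methyl]-4,6-bis(triethylsilyloxy)hept-2-enoate | COc1ccc(COC[C@](C)(O[Si](CC)(CC)CC)C[C@@H](O[Si](CC)(CC)CC)/C=C(\CB2OC(C)(C)C(C)(C)O2)C(=O)OC)cc1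
F4 | step 15 | borate: O-(4,4,5,5-tetramethyl-1,3,2-dioxaborolan-2-yl) derivative of hydroxy ester 23 | COC(=O)C(=C)[C@@H]([C@@H](OB1OC(C)(C)C(C)(C)O1)/C=C(/CO[Si](c1ccccc1)(c1ccccc1)C(C)(C)C)C#C[Si](C)(C)C)[C@H](O[Si](CC)(CC)CC)C[C@@](C)(O[Si](CC)(CC)CC)COCc1ccc(OC)cc1
F5 | step 19 | iodo enal: (2Z)-4-[(tert-butyldiphenylsilyl)oxy]-3-iodobut-2-enal | O=C/C=C(\I)CO[Si](c1ccccc1)(c1ccccc1)C(C)(C)C
F6 | step 19 | hydroxy ester: iodovinyl analogue of 23 (C4–I in place of the silylalkyne; I cis to C6) | COC(=O)C(=C)[C@@H]([C@@H](O)/C=C(\I)CO[Si](c1ccccc1)(c1ccccc1)C(C)(C)C)[C@H](O[Si](CC)(CC)CC)C[C@@](C)(O[Si](CC)(CC)CC)COCc1ccc(OC)cc1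
F7 | step 19 | iodovinyl cis-lactone: iodovinyl analogue of 24 | C=C1C(=O)O[C@@H](/C=C(\I)CO[Si](c2ccccc2)(c2ccccc2)C(C)(C)C)[C@H]1[C@H](O[Si](CC)(CC)CC)C[C@@](C)(O[Si](CC)(CC)CC)COCc1ccc(OC)cc1
F8 | step 19 | primary alcohol: F7 with CH2OH in place of CH2OPMB | C=C1C(=O)O[C@@H](/C=C(\I)CO[Si](c2ccccc2)(c2ccccc2)C(C)(C)C)[C@H]1[C@H](O[Si](CC)(CC)CC)C[C@@](C)(O[Si](CC)(CC)CC)CO
F9 | step 19 | aldehyde: F8 oxidised at C1 | C=C1C(=O)O[C@@H](/C=C(\I)CO[Si](c2ccccc2)(c2ccccc2)C(C)(C)C)[C@H]1[C@H](O[Si](CC)(CC)CC)C[C@@](C)(O[Si](CC)(CC)CC)C=O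
F10 | step 19 | terminal propargylic alcohol: ethynyl adduct of F9 (both C1 epimers) | C=C1C(=O)O[C@@H](/C=C(\I)CO[Si](c2ccccc2)(c2ccccc2)C(C)(C)C)[C@H]1[C@H](O[Si](CC)(CC)CC)C[C@@](C)(O[Si](CC)(CC)CC)C(O)C#C
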